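Both dihydropyran rings are retrons of an inverse-electron-demand oxa-Diels–Alder reaction: in each, O1–C2 and C3–C4 can come from a tropolone ortho-quinone methide (O=C9a–C4a=CH2) and one terminal C=C of a linear polyene. The almost twofold-symmetric target thus collapses to two molecules of one hydroxymethyl tropolone and (3E,5E,7E)-nona-1,3,5,7-tetraene. In the key step a chiral Brønsted acid dehydrates the tropolone to the quinone methide and steers two cycloadditions: the vinyl terminus gives the 3-unsubstituted ring, the (E)-propenyl terminus the trans-2,3-disubstituted ring. Four bonds, two rings and three stereocentres arise in one operation. The tropolone is built from 2-methylanisole by dibromocarbene ring expansion.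

Key step: step 8

Remarks on the chemistry
- Locants: each half is numbered as a 3,4-dihydro-2H-cyclohepta[b]pyran (O1, C2, C3, C4, C4a, C5 to C9, C9a). Unprimed locants belong to the half with the 3-methyl group, primed locants to the half without it. The target is (2R,3R,2′R).
- Tropolones are written as one tautomer; the tautomers interconvert rapidly.
- Compounds 3, 4 and 5 are racemic (one enantiomer drawn); all their stereocentres are erased in step 4.
- Assumption: the sense of induction of the chiral acid in step 8 cannot be predicted with confidence. The (R)-catalyst is written; its antipode is used if a trial run shows the opposite sense.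

Step 1
Reactants: 1 2-methylanisole
Product: 2 1-methoxy-2-methylcyclohexa-1,4-diene
Conditions: Li, liquid NH3, THF, t-BuOH, −78 to −33 °C; then NH4Cl
Reagents that add atoms: none
Why: Birch reduction; both donor substituents stay on sp2 carbons, so the 2,5-dihydro isomer with a tetrasubstituted enol-ether C=C should form.

Step 2
Reactants: 2 1-methoxy-2-methylcyclohexa-1,4-diene
Product: 3 (±)-7,7-dibromo-1-methoxy-6-methylbicyclo[4.1.0]hept-3-ene
Conditions: CHBr3, KOt-Bu, pentane, −20 to 0 °C
Reagents that add atoms: bromoform, BrC(Br)Br
Why: Dibromocarbene cyclopropanation; the electrophilic carbene should select the electron-rich tetrasubstituted enol-ether C=C over the disubstituted one, the ring fusion can only be cis, and the product is racemic.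

Step 3
Reactants: 3 (±)-7,7-dibromo-1-methoxy-6-methylbicyclo[4.1.0]hept-3-ene
Product: 4 (±)-7,7-dibromo-1-methoxy-6-methylbicyclo[4.1.0]heptane-3,4-diol (cis-diol, anti to the CBr2 bridge)
Conditions: OsO4 (2 mol %), N-methylmorpholine N-oxide, acetone/H2O, rt
Reagents that add atoms: osmium tetroxide, O=[Os](=O)(=O)=O; N-methylmorpholine N-oxide, C[N+]1([O-])CCOCC1; water, O
Why: Upjohn syn-dihydroxylation of the remaining C=C, expected anti to the CBr2 bridge because the endo bromine shields the syn face; the two new stereocentres are destroyed in step 4.

Step 4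
Reactants: 4 (±)-7,7-dibromo-1-methoxy-6-methylbicyclo[4.1.0]heptane-3,4-diol
Product: 6 5-bromo-2-hydroxy-4-methoxy-6-methylcyclohepta-2,4,6-trien-1-one, via bicyclic 1,2-diketone 5 (not isolated)
Conditions: trifluoroacetic anhydride, DMSO, CH2Cl2, −60 °C; then Et3N, −60 °C to rt
Reagents that add atoms: none
Why: Swern-type oxidation with anhydride-activated DMSO should take the cis-diol to diketone 5 without C–C cleavage; the enolised diketone then opens the C1–C6 cyclopropane bond with loss of bromide (gem-dibromocyclopropane ring expansion) and tautomerises to the tropolone, leaving Br on C5 between OMe and Me.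

Step 5
Reactants: 6 5-bromo-2-hydroxy-4-methoxy-6-methylcyclohepta-2,4,6-trien-1-one
Product: 7 5-bromo-2,4-dihydroxy-6-methylcyclohepta-2,4,6-trien-1-one
Conditions: 2 M aq HCl, 1,4-dioxane, 80 °C
Reagents that add atoms: water, O
Why: Acid hydrolysis of a vinylogous methyl ester (water adds to C4 of the protonated tropolone and methanol is expelled), the classical cleavage of tropolone methyl ethers; the C–Br bond should be untouched.

Step 6
Reactants: 7 5-bromo-2,4-dihydroxy-6-methylcyclohepta-2,4,6-trien-1-one
Product: 8 2,4-dihydroxy-5-(hydroxymethyl)-6-methylcyclohepta-2,4,6-trien-1-one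
Conditions: Bu3SnCH2OH, Pd(PPh3)4 (10 mol %), 1,4-dioxane, 90 °C
Reagents that add atoms: (tributylstannyl)methanol, CCCC[Sn](CCCC)(CCCC)CO
Why: Migita–Kosugi–Stille hydroxymethylation replaces Br on C5 by CH2OH under neutral conditions that tolerate the acidic OH groups and should not ionise the new o-hydroxybenzylic alcohol.

Step 7
Reactants: 9 (2E,4E)-hexa-2,4-dienal
Product: 10 (3E,5E,7E)-nona-1,3,5,7-tetraene
Conditions: diethyl allylphosphonate, n-BuLi, THF, HMPA, −78 °C to rt; kept as a cold pentane solution with BHT
Reagents that add atoms: diethyl allylphosphonate, C=CCP(=O)(OCC)OCC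
Why: Horner–Wadsworth–Emmons olefination; the α-lithiated allylphosphonate should react at its α-carbon and eliminate to the (E)-alkene, so the new C3=C4 bond is E and the existing E,E-diene is untouched.

Step 8
Reactants: 8 2,4-dihydroxy-5-(hydroxymethyl)-6-methylcyclohepta-2,4,6-trien-1-one (2.4 equiv, added in portions); 10 (3E,5E,7E)-nona-1,3,5,7-tetraene
Product: 13 (2R,3R)-8-hydroxy-2-{(1E,3E)-4-[(2R)-8-hydroxy-5-methyl-7-oxo-2,3,4,7-tetrahydrocyclohepta[b]pyran-2-yl]buta-1,3-dien-1-yl}-3,5-dimethyl-3,4-dihydrocyclohepta[b]pyran-7(2H)-one, via tropolone o-quinone methide 11 (not isolated), via mono-cycloadduct 12 (not isolated)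
Conditions: (R)-N-triflylphosphoramide of 3,3′-bis(2,4,6-triisopropylphenyl)-1,1′-bi-2-naphthol (10 mol %), 5 Å molecular sieves, CHCl3, −20 °C to rt
Reagents that add atoms: none
Why: Proposed new method: the acid ionises the benzylic C–OH of 8 and the resulting quinone methide 11 stays hydrogen-bonded/ion-paired to the chiral phosphoramide anion while its electron-poor O=C–C=CH2 unit adds across a terminal C=C of the polyene in an asynchronous inverse-electron-demand oxa-[4+2] cycloaddition (CH2 to the terminal carbon, O to the inner carbon, where the developing positive charge is delocalised over the rest of the polyene); the closest known reaction types are the thermal hetero-Diels–Alder reaction of tropolone o-quinone methides with alkenes and the chiral phosphoric-acid-type catalysed [4+2] cycloadditions of in situ generated benzenoid o-quinone methides with styrenes or tethered alkenes, neither of which has been shown under catalyst control for a tropolone quinone methide and an acyclic polyene. Each dihydropyran ring is closed by the cycloaddition itself, C–C and C–O bond in one six-membered transition state (in the stepwise limit a 6-exo capture of the dienyl cation by the tropolone oxygen). C2′ and C2 are set by the catalyst, which should present the same alkene face at both termini, and C3 follows stereospecifically from the (E)-propenyl geometry (suprafacial addition, 2,3-trans). Since two catalyst-controlled events take place on one molecule, the homochiral (2R,3R,2′R) product should be enriched beyond the selectivity of a single event (Horeau-type amplification), mismatched events ending in separable diastereomers. The step needs site selectivity for the two termini over the inner C=C bonds; the vinyl CH2 and the methyl-capped propenyl carbon are the most nucleophilic and least hindered positions, and the diene that remains is deactivated by two allylic C–O bonds.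

Compound list
1 | 2-methylanisole (1-methoxy-2-methylbenzene) | COc1ccccc1C | starting material
2 | 1-methoxy-2-methylcyclohexa-1,4-diene | COC1=C(C)CC=CC1 | intermediate
3 | (±)-7,7-dibromo-1-methoxy-6-methylbicyclo[4.1.0]hept-3-ene (one enantiomer drawn) | CO[C@@]12CC=CC[C@]1(C)C2(Br)Br | intermediate
4 | (±)-7,7-dibromo-1-methoxy-6-methylbicyclo[4.1.0]heptane-3,4-diol, cis-diol anti to the CBr2 bridge (one enantiomer drawn) | CO[C@@]12C[C@@H](O)[C@@H](O)C[C@]1(C)C2(Br)Br | intermediate
5 | (±)-7,7-dibromo-1-methoxy-6-methylbicyclo[4.1.0]heptane-3,4-dione (one enantiomer drawn) | CO[C@@]12CC(=O)C(=O)C[C@]1(C)C2(Br)Br | intermediate (not isolated)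
6 | 5-bromo-2-hydroxy-4-methoxy-6-methylcyclohepta-2,4,6-trien-1-one | COc1cc(O)c(=O)cc(C)c1Br | intermediate
7 | 5-bromo-2,4-dihydroxy-6-methylcyclohepta-2,4,6-trien-1-one | Cc1cc(=O)c(O)cc(O)c1Br | intermediate
8 | 2,4-dihydroxy-5-(hydroxymethyl)-6-methylcyclohepta-2,4,6-trien-1-one | Cc1cc(=O)c(O)cc(O)c1CO | intermediate
9 | (2E,4E)-hexa-2,4-dienal | C/C=C/C=C/C=O | starting material
10 | (3E,5E,7E)-nona-1,3,5,7-tetraene | C=C/C=C/C=C/C=C/C | intermediate
11 | 2-hydroxy-6-methyl-5-methylidenecyclohepta-2,6-diene-1,4-dione (tropolone o-quinone methide) | C=C1C(C)=CC(=O)C(O)=CC1=O | intermediate (not isolated)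
12 | (2R)-2-[(1E,3E,5E)-hepta-1,3,5-trien-1-yl]-8-hydroxy-5-methyl-3,4-dihydrocyclohepta[b]pyran-7(2H)-one | C/C=C/C=C/C=C/[C@H]1CCc2c(C)cc(=O)c(O)cc2O1 | intermediate (not isolated)
13 | (2R,3R)-8-hydroxy-2-{(1E,3E)-4-[(2R)-8-hydroxy-5-methyl-7-oxo-2,3,4,7-tetrahydrocyclohepta[b]pyran-2-yl]buta-1,3-dien-1-yl}-3,5-dimethyl-3,4-dihydrocyclohepta[b]pyran-7(2H)-one | Cc1cc(=O)c(O)cc2c1C[C@@H](C)[C@H](/C=C/C=C/[C@H]1CCc3c(C)cc(=O)c(O)cc3O1)O2 | target

Total step count: 8
Longest linear sequence: 7 steps (steps 1 to 6, then step 8)

Steps most likely to fail

1. Step 8 (key step, proposed new method). What may go wrong: an uncatalysed or substrate-acid-catalysed background cycloaddition outside the chiral pocket, giving poor facial selectivity; acid-induced oligomerisation of the tetraene or self-condensation of the quinone methide with 8; reversible ionisation of the doubly allylic C2–O bonds eroding configuration. Fallback with known chemistry, replacing catalyst control by separation: it sets out from 8 and 10. Heating 8 (2.4 equiv) with 10 and a trace of BHT in toluene at 140–150 °C in a sealed tube, without acid, should generate 11 thermally and give the twofold cycloadduct without absolute control. That mixture would hold 13 together with its (2S,3S,2′S)-enantiomer F1, the heterochiral (2R,3R,2′S)-diastereomer F2 and the heterochiral (2S,3S,2′R)-diastereomer F3; the 2,3-trans relationship stays fixed by the alkene geometry. F2 and F3 are diastereomers of 13 and should be removable on silica or by reversed-phase HPLC. 13 would then be separated from F1 by preparative HPLC on a chiral stationary phase, for example amylose tris(3,5-dimethylphenylcarbamate). The fallback comes back to the route at 13.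

2. Step 6. What may go wrong: slow transmetalation of the α-hydroxyalkyl stannane at the di-ortho-substituted aryl–palladium centre, with protodestannylation of the reagent by the acidic substrate and thermal loss of water from the product. Fallback that couples a fast-transmetalating two-carbon unit and degrades it: it sets out from 7. Suzuki–Miyaura coupling with potassium vinyltrifluoroborate (PdCl2(dppf), Cs2CO3, THF/H2O, 70 °C) should give 5-ethenyl-2,4-dihydroxy-6-methylcyclohepta-2,4,6-trien-1-one F4. Lemieux–Johnson cleavage (OsO4 cat., NaIO4, 2,6-lutidine, dioxane/H2O) should give 5-formyl-2,4-dihydroxy-6-methylcyclohepta-2,4,6-trien-1-one F5. NaBH4 in MeOH at 0 °C should reduce only the aldehyde, the tropolonate being inert, and the fallback comes back to the route at 8.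

3. Step 7. What may go wrong: γ-attack of the allyl anion, incomplete E-selectivity at the new C3=C4 bond, and loss of the volatile, polymerisable tetraene on isolation. Fallback that makes the terminal C=C last, where no alkene geometry is at stake: it sets out from 9. Wittig reaction with (triphenylphosphoranylidene)acetaldehyde (1 equiv, toluene, 80 °C; stabilised ylide, E-selective) should give (2E,4E,6E)-octa-2,4,6-trienal F6. Methylenation with Ph3P=CH2 (from methyltriphenylphosphonium bromide and KHMDS, THF, −78 to 0 °C) should then give the tetraene, and the fallback comes back to the route at 10.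

Further compounds
F1 | step 8 | (2S,3S,2′S)-enantiomer of 13 | Cc1cc(=O)c(O)cc2c1C[C@H](C)[C@@H](/C=C/C=C/[C@@H]1CCc3c(C)cc(=O)c(O)cc3O1)O2
F2 | step 8 | (2R,3R,2′S)-diastereomer of 13 | Cc1cc(=O)c(O)cc2c1C[C@@H](C)[C@H](/C=C/C=C/[C@@H]1CCc3c(C)cc(=O)c(O)cc3O1)O2
F3 | step 8 | (2S,3S,2′R)-diastereomer of 13 | Cc1cc(=O)c(O)cc2c1C[C@H](C)[C@@H](/C=C/C=C/[C@H]1CCc3c(C)cc(=O)c(O)cc3O1)O2
F4 | step 6 | 5-ethenyl-2,4-dihydroxy-6-methylcyclohepta-2,4,6-trien-1-one | Cc1cc(=O)c(O)cc(O)c1C=C
F5 | step 6 | 5-formyl-2,4-dihydroxy-6-methylcyclohepta-2,4,6-trien-1-one | Cc1cc(=O)c(O)cc(O)c1C=O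
F6 | step 7 | (2E,4E,6E)-octa-2,4,6-trienal | C/C=C/C=C/C=C/C=O
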